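**Retrosynthetic overview**
1. Target 16 ⇐ C6 ketone 15 by chelation-controlled hydride delivery (sets C6; germacrane numbering, see the note below).
2. Key disconnection C6–C7: 15 ⇐ open-chain epoxy aldehyde 14, by an acyl-radical ring closure onto the butenolide that expels isobutyrate (closes the ten-membered ring, sets C7, unveils the exo-methylene).
3. 14 ⇐ enal 7 + silyloxyfuran 9 (C8–C9, anti vinylogous Mukaiyama aldol), then double isobutyrylation and oxidation at C6.
4. 7 ⇐ hex-1-en-5-yne: carboalumination/CH2O (C4=C5, C15, C6), Sharpless epoxidation (C4, C5), cross-metathesis with methacrolein (C1=C10, C9, C14).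
5. Ring order: oxirane (step 2), butenolide brought in as a furanone (step 6), ten-membered carbocycle last (step 9).

Note on numbering: germacrane numbering is used for the skeleton (C1=C10 alkene, C4–C5 oxirane, C6 OH, C7/C8 lactone fusion, C9 ester, C11=C13 methylene, C12 carbonyl).

Assumption: hex-1-en-5-yne and 3-(hydroxymethyl)furan-2(5H)-one are taken as catalogue chemicals, and the pseudo-enantiomer of the cinchona salt in step 6 is the one that gives the (5R) butenolide.

**Step 1**
Reactants: 1 hex-1-en-5-yne
Product: 3 (2E)-3-methylhepta-2,6-dien-1-ol, via alkenyldimethylalane 2 (not isolated)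
Conditions: AlMe3, Cp2ZrCl2 (20 mol%), CH2Cl2, 0 °C to rt; then (CH2O)n, rt; aq. HCl work-up
Reagents that add atoms: trimethylaluminium C[Al](C)C; paraformaldehyde (reacts as formaldehyde) C=O
Why: Negishi Cp2ZrCl2-catalysed carboalumination adds Me–Al syn across the terminal alkyne (much faster than across the 1-alkene) with Al on the terminal carbon, and the alkenylalane is hydroxymethylated with retention, which fixes the E trisubstituted C4=C5 alkene with its C15 methyl and the C6 oxygen.

**Step 2**
Reactants: 3 (2E)-3-methylhepta-2,6-dien-1-ol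
Product: 4 [(2S,3S)-3-(but-3-en-1-yl)-3-methyloxiran-2-yl]methanol
Conditions: Ti(OiPr)4 (5 mol%), L-(+)-diethyl tartrate (6 mol%), t-BuOOH, 4 Å molecular sieves, CH2Cl2, −20 °C
Reagents that add atoms: tert-butyl hydroperoxide CC(C)(C)OO
Why: Sharpless asymmetric epoxidation of the allylic alcohol (the isolated terminal alkene is inert) with L-(+)-tartrate gives the (2S,3S) epoxy alcohol, as with geraniol, which sets C4 and C5 of the target by reagent control.

**Step 3**
Reactants: 4 [(2S,3S)-3-(but-3-en-1-yl)-3-methyloxiran-2-yl]methanol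
Product: 5 {[(2S,3S)-3-(but-3-en-1-yl)-3-methyloxiran-2-yl]methoxy}(triethyl)silane
Conditions: Et3SiCl, imidazole, CH2Cl2, 0 °C
Reagents that add atoms: chlorotriethylsilane CC[Si](Cl)(CC)CC
Why: Standard silyl ether formation masks the C6 oxygen through steps 4 to 7 with a group that step 8 oxidises off in a single operation.

**Step 4**
Reactants: 5 {[(2S,3S)-3-(but-3-en-1-yl)-3-methyloxiran-2-yl]methoxy}(triethyl)silane; 6 methacrolein (2-methylprop-2-enal)
Product: 7 (2E)-2-methyl-5-[(2S,3S)-2-methyl-3-{[(triethylsilyl)oxy]methyl}oxiran-2-yl]pent-2-enal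
Conditions: second-generation Grubbs catalyst RuCl2(=CHPh)(PCy3)(SIMes) (5 mol%), methacrolein (5 equiv), CH2Cl2, 40 °C
Reagents that add atoms: none
Why: Olefin cross-metathesis of the terminal alkene with excess methacrolein gives the thermodynamically favoured E 2-methyl-2-enal and leaves the epoxide and silyl ether alone, which sets the 1(10)E alkene with C14 and the C9 carbonyl.

**Step 5**
Reactants: 8 3-(hydroxymethyl)furan-2(5H)-one
Product: 9 trimethyl({2-[(trimethylsilyl)oxy]furan-3-yl}methoxy)silane
Conditions: Me3SiCl (2.4 equiv), Et3N (2.6 equiv), Et2O, 0 °C to rt; filter, distil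
Reagents that add atoms: chlorotrimethylsilane C[Si](C)(C)Cl
Why: Soft enolisation with O-silylation turns the butenolide into the aromatic 2-silyloxyfuran (the dienolate equivalent for a vinylogous Mukaiyama aldol) and caps the primary alcohol as an ether that cannot be expelled from the dienolate.

**Step 6**
Reactants: 7 (2E)-2-methyl-5-[(2S,3S)-2-methyl-3-{[(triethylsilyl)oxy]methyl}oxiran-2-yl]pent-2-enal; 9 trimethyl({2-[(trimethylsilyl)oxy]furan-3-yl}methoxy)silane
Product: 11 (5R)-5-{(1S,2E)-1-hydroxy-2-methyl-5-[(2S,3S)-2-methyl-3-{[(triethylsilyl)oxy]methyl}oxiran-2-yl]pent-2-en-1-yl}-3-(hydroxymethyl)furan-2(5H)-one, via bis(trimethylsilyl) aldol adduct 10 (not isolated)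
Conditions: cinchona 9-amino thiourea ammonium carboxylate salt (10 mol%), CH2Cl2, −20 °C; then citric acid, MeOH, 0 °C
Reagents that add atoms: none
Why: Vinylogous Mukaiyama aldol at the furan 5-position under chiral ammonium carboxylate (Lewis-base) activation, the open-transition-state manifold that gives the anti (erythro) adduct, sets C8 (R) and C9 (S) by catalyst control remote from the epoxide, and brief acid methanolysis then removes both trimethylsilyl groups but not the triethylsilyl ether.

**Step 7**
Reactants: 11 (the diol from step 6); 12 2-methylpropanoyl chloride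
Product: 13 [(5R)-5-{(1S,2E)-2-methyl-1-(2-methylpropanoyloxy)-5-[(2S,3S)-2-methyl-3-{[(triethylsilyl)oxy]methyl}oxiran-2-yl]pent-2-en-1-yl}-2-oxo-2,5-dihydrofuran-3-yl]methyl 2-methylpropanoate
Conditions: 2-methylpropanoyl chloride (2.4 equiv in all), pyridine (4 equiv), DMAP (5 mol%), CH2Cl2, −20 to 0 °C
Reagents that add atoms: 2-methylpropanoyl chloride (second equivalent of 12) CC(C)C(Cl)=O
Why: DMAP-catalysed acylation of both alcohols, each with one equivalent of the acid chloride and with retention, installs the C9 isobutyrate of the target and turns the C13 oxygen into the leaving group used in step 9, while the weak base avoids elimination of the δ-acyloxy butenolide.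

**Step 8**
Reactants: 13 (the bis-isobutyrate from step 7)
Product: 14 [(5R)-5-{(1S,2E)-5-[(2S,3R)-3-formyl-2-methyloxiran-2-yl]-2-methyl-1-(2-methylpropanoyloxy)pent-2-en-1-yl}-2-oxo-2,5-dihydrofuran-3-yl]methyl 2-methylpropanoate
Conditions: (COCl)2, DMSO, CH2Cl2, −78 to −30 °C; then Et3N, −78 °C, cold quench
Reagents that add atoms: none
Why: Swern oxidation of a primary triethylsilyl ether cleaves the silyl group and oxidises the carbinol in one pot, giving the α,β-epoxy aldehyde without touching the esters, butenolide or epoxide.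

**Step 9**
Reactants: 14 (the epoxy aldehyde from step 8)
Product: 15 (1(10)E,4S,5R,7R,8R,9S)-4,5-epoxy-9-(2-methylpropanoyloxy)-6-oxogermacra-1(10),11(13)-dien-12,8-olide
Conditions: (Bu4N)4[W10O32] (5 mol%), MeCN (2 mM), 390 nm LED, 20 °C, argon; filter through Florisil, use at once
Reagents that add atoms: none
Why: Proposed new method: photoexcited [W10O32]4− abstracts the aldehydic hydrogen (polarity-matched hydrogen-atom transfer) to give a nucleophilic acyl σ-radical that cannot open the neighbouring epoxide and is slow to lose CO, small-ring closure onto C1=C10 is blocked because it would give a trans-fused epoxide, so it adds 10-exo to C7 of the butenolide on the face anti to the C8 side chain (trans-fused lactone) and the α-lactone radical is reduced by the reduced cluster [W10O32]5− to an enolate that expels isobutyrate to give the exo-methylene and turn the catalyst over; the closest known reaction types are (Bu4N)4[W10O32]-photocatalysed hydroacylation of electron-poor alkenes by aldehydes, acyl-radical macrocyclisation onto acrylates and radical allylation with 2-(acyloxymethyl)acrylates.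

**Step 10**
Reactants: 15 (the epoxy ketone from step 9)
Product: 16 (1(10)E,4S,5S,6S,7S,8R,9S)-4,5-epoxy-6-hydroxy-9-(2-methylpropanoyloxy)germacra-1(10),11(13)-dien-12,8-olide
Conditions: Zn(BH4)2, Et2O, −40 °C; then aq. NH4Cl
Reagents that add atoms: none
Why: Chelation-controlled reduction in which zinc bridges the ketone and epoxide oxygens and hydride attacks the face away from the C4 substituents gives, as in acyclic α,β-epoxy ketones, the erythro (anti) epoxy alcohol, here 6S, under neutral cold conditions that leave the methylene lactone, the ester and the labile C7 centre untouched.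

**Compound list**
1 | hex-1-en-5-yne | C=CCCC#C | starting material
2 | dimethyl[(1E)-2-methylhexa-1,5-dien-1-yl]alumane | C=CCC/C(C)=C/[Al](C)C | intermediate
3 | (2E)-3-methylhepta-2,6-dien-1-ol | C=CCC/C(C)=C/CO | intermediate
4 | [(2S,3S)-3-(but-3-en-1-yl)-3-methyloxiran-2-yl]methanol | C=CCC[C@]1(C)O[C@H]1CO | intermediate
5 | {[(2S,3S)-3-(but-3-en-1-yl)-3-methyloxiran-2-yl]methoxy}(triethyl)silane | C=CCC[C@]1(C)O[C@H]1CO[Si](CC)(CC)CC | intermediate
6 | methacrolein (2-methylprop-2-enal) | CC(=C)C=O | starting material
7 | (2E)-2-methyl-5-[(2S,3S)-2-methyl-3-{[(triethylsilyl)oxy]methyl}oxiran-2-yl]pent-2-enal | O=C/C(C)=C/CC[C@]1(C)O[C@H]1CO[Si](CC)(CC)CC | intermediate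
8 | 3-(hydroxymethyl)furan-2(5H)-one | OCC1=CCOC1=O | starting material
9 | trimethyl({2-[(trimethylsilyl)oxy]furan-3-yl}methoxy)silane | C[Si](C)(C)OCc1ccoc1O[Si](C)(C)C | intermediate
10 | bis(trimethylsilyl) ether of 11 (silyl groups on the C9 and C13 oxygens) | C[Si](C)(C)OCC1=C[C@@H](OC1=O)[C@@H](O[Si](C)(C)C)/C(C)=C/CC[C@]1(C)O[C@H]1CO[Si](CC)(CC)CC | intermediate
11 | (5R)-5-{(1S,2E)-1-hydroxy-2-methyl-5-[(2S,3S)-2-methyl-3-{[(triethylsilyl)oxy]methyl}oxiran-2-yl]pent-2-en-1-yl}-3-(hydroxymethyl)furan-2(5H)-one | OCC1=C[C@@H](OC1=O)[C@@H](O)/C(C)=C/CC[C@]1(C)O[C@H]1CO[Si](CC)(CC)CC | intermediate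
12 | 2-methylpropanoyl chloride | CC(C)C(Cl)=O | starting material
13 | [(5R)-5-{(1S,2E)-2-methyl-1-(2-methylpropanoyloxy)-5-[(2S,3S)-2-methyl-3-{[(triethylsilyl)oxy]methyl}oxiran-2-yl]pent-2-en-1-yl}-2-oxo-2,5-dihydrofuran-3-yl]methyl 2-methylpropanoate | CC(C)C(=O)OCC1=C[C@@H](OC1=O)[C@@H](OC(=O)C(C)C)/C(C)=C/CC[C@]1(C)O[C@H]1CO[Si](CC)(CC)CC | intermediate
14 | [(5R)-5-{(1S,2E)-5-[(2S,3R)-3-formyl-2-methyloxiran-2-yl]-2-methyl-1-(2-methylpropanoyloxy)pent-2-en-1-yl}-2-oxo-2,5-dihydrofuran-3-yl]methyl 2-methylpropanoate | CC(C)C(=O)OCC1=C[C@@H](OC1=O)[C@@H](OC(=O)C(C)C)/C(C)=C/CC[C@]1(C)O[C@H]1C=O | intermediate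
15 | (1(10)E,4S,5R,7R,8R,9S)-4,5-epoxy-9-(2-methylpropanoyloxy)-6-oxogermacra-1(10),11(13)-dien-12,8-olide | C=C1C(=O)O[C@@H]2[C@@H]1C(=O)[C@@H]1O[C@@]1(C)CC/C=C(\C)[C@@H]2OC(=O)C(C)C | intermediate
16 | (1(10)E,4S,5S,6S,7S,8R,9S)-4,5-epoxy-6-hydroxy-9-(2-methylpropanoyloxy)germacra-1(10),11(13)-dien-12,8-olide | C=C1C(=O)O[C@@H]2[C@@H]1[C@H](O)[C@@H]1O[C@@]1(C)CC/C=C(\C)[C@@H]2OC(=O)C(C)C | target

**Totals**
Total step count: 10. Longest linear sequence: 9 (steps 1–4 and 6–10; step 5 is a one-step side branch).

**Three steps most likely to fail**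

Step 9 is the riskiest. A ten-membered radical ring closure is slow, hydrogen abstraction could also occur at allylic positions, and ketone 15 can isomerise to the endocyclic butenolide. The fallback sets out from 14 and comes back at 16, bypassing 15. It is a polar umpolung allylation: Pd(PPh3)4 (zerovalent palladium, 10 mol%) and Et2Zn in THF at high dilution. The activated primary allylic isobutyrate ionises first to a π-allyl complex of palladium, which is transmetallated to an allylzinc. This adds through C7 to the aldehyde in a closed chair (C6/C7 anti, attack anti to the C8 chain) under Felkin control by the epoxide, giving 16 directly.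

Step 6 is next. The anti/syn ratio and the enantioselectivity are untested for a 3-substituted silyloxyfuran with an α-branched enal. The fallback sets out from 7 and 8 and comes back at 11, skipping 9 and 10. It is a direct vinylogous aldol of the free furanone 8 with 7 under a bifunctional cinchona squaramide–tertiary amine catalyst (10 mol%, CH2Cl2, rt). This uses a hydrogen-bonded ammonium dienolate instead of a silyl dienol ether and is also anti-selective.

Step 10 is third. The macrocycle may override the chelation model and deliver hydride to the wrong face. The fallback sets out from 15 and comes back at 16. The reduction product is then the 6-epimeric alcohol F1. A Mitsunobu reaction with formic acid (PPh3, DIAD, toluene, 0 °C) inverts C6 to give the (6S)-formate F2. KHCO3 in MeOH at 0 °C then cleaves the formate selectively in the presence of the isobutyrate and the methylene lactone to give 16.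

**Further compounds**
F0 | step 6 | none | none
F0 | step 9 | none | none
F1 | step 10 | (1(10)E,4S,5S,6R,7S,8R,9S)-4,5-epoxy-6-hydroxy-9-(2-methylpropanoyloxy)germacra-1(10),11(13)-dien-12,8-olide (6-epimer of 16) | C=C1C(=O)O[C@@H]2[C@@H]1[C@@H](O)[C@@H]1O[C@@]1(C)CC/C=C(\C)[C@@H]2OC(=O)C(C)C
F2 | step 10 | (1(10)E,4S,5S,6S,7S,8R,9S)-4,5-epoxy-6-(formyloxy)-9-(2-methylpropanoyloxy)germacra-1(10),11(13)-dien-12,8-olide (6-O-formate of 16) | C=C1C(=O)O[C@@H]2[C@@H]1[C@H](OC=O)[C@@H]1O[C@@]1(C)CC/C=C(\C)[C@@H]2OC(=O)C(C)C
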